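**Retrosynthetic overview**

1. The target is a centrosymmetric bis-pyranone; the last operations are only O-methylation of a bis(4-hydroxy-2-pyranone) and release of the two phenols.
2. Both pyranone rings are cut back together (two-directional) to a 2,4-diaryl-cyclobutane-1,3-dicarboxylic acid: acid chloride plus dioxinone dienolate, then acylketene ring closure.
3. The cyclobutane is not made by [2+2] dimerisation of a styryl unit; it is bought as trans-cyclobutane-1,3-dicarboxylic acid.
4. Key step: two trans-disposed 8-aminoquinoline amides each deliver one aryl group cis to themselves, from opposite faces, in one twofold C(sp3)–H arylation that sets the whole 1α,2α,3β,4β array.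
5. Ring order: cyclobutane (purchased), then the two aryl groups, then both pyranone rings last and at the same time.

Assumption: the SMILES encodes the head-to-tail, α-truxillic-type (1α,2α,3β,4β) dimer, which has an inversion centre and is achiral, so the "single enantiomer" is this single meso diastereomer and only relative configuration must be controlled; the four starting materials are taken as catalogue compounds.

**Step 1**
Reactants: 1 trans-cyclobutane-1,3-dicarboxylic acid; 2 quinolin-8-amine (8-aminoquinoline, 2.3 equiv)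
Product: 3 trans-N1,N3-di(quinolin-8-yl)cyclobutane-1,3-dicarboxamide
Conditions: N-(3-dimethylaminopropyl)-N'-ethylcarbodiimide hydrochloride (EDC·HCl, 2.6 equiv), DMAP (0.5 equiv), CH2Cl2, 0 °C to rt
Reagents that add atoms: none
Why: DMAP-catalysed carbodiimide amide coupling of both carboxyl groups; no ring carbon is touched, so the trans-1,3 relationship bought with 1 is kept.

**Step 2**
Reactants: 3 trans-N1,N3-di(quinolin-8-yl)cyclobutane-1,3-dicarboxamide; 4 1-iodo-4-(methoxymethoxy)benzene (5 equiv)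
Product: 6 (1α,2α,3β,4β)-2,4-bis[4-(methoxymethoxy)phenyl]-N1,N3-di(quinolin-8-yl)cyclobutane-1,3-dicarboxamide (meso), via mono-aryl bis-amide 5 (not isolated)
Conditions: Pd(OAc)2 (15 mol %), AgOAc (4 equiv), PivOH (0.3 equiv), toluene, 110 °C, sealed tube
Reagents that add atoms: none
Why: Proposed new method: each 8-aminoquinoline amide binds divalent palladium N,N-bidentately and can reach only a β-methylene C–H on its own face through a cis-fused five-membered palladacycle (concerted metalation–deprotonation, oxidative addition of 4 to give tetravalent palladium, C–C reductive elimination, AgOAc as iodide scavenger), so each aryl enters cis to the amide that delivered it; after the first arylation (5) the amide that has not yet acted lies on the open face with no cis neighbour and should direct the second aryl to C4 from the opposite face, giving the 2,4-trans-diaryl (1α,2α,3β,4β) array in one operation, whereas a second arylation by the first amide (which must build an all-cis aryl/amide/aryl triad) is the competing path to the 2,4-cis-diaryl isomer; the closest known reaction type is the aminoquinoline-directed, palladium-catalysed cis-selective methylene C–H arylation of cyclobutanecarboxamides.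

**Step 3**
Reactants: 6 (1α,2α,3β,4β)-2,4-bis[4-(methoxymethoxy)phenyl]-N1,N3-di(quinolin-8-yl)cyclobutane-1,3-dicarboxamide
Product: 9 (1α,2α,3β,4β)-2,4-bis[4-(methoxymethoxy)phenyl]cyclobutane-1,3-dicarboxylic acid, via bis(N-Boc) imide 7 (not isolated), via bis-peroxy acid 8 (not isolated)
Conditions: Boc2O (6 equiv), DMAP (2 equiv), MeCN, 60 °C; concentrate; LiOH·H2O (6 equiv), 30% aq. H2O2 (20 equiv), THF/H2O 3:1, 0 °C to rt; aq. Na2SO3; cold 1 M HCl to pH 3
Reagents that add atoms: di-tert-butyl dicarbonate, CC(C)(C)OC(=O)OC(=O)OC(C)(C)C (Boc groups, held only in 7); hydrogen peroxide, OO (as lithium hydroperoxide: the peroxy oxygens of 8 and one oxygen of each CO2H in 9)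
Why: N-Boc activation twists each secondary amide so that the small α-effect nucleophile hydroperoxide attacks the acyl carbon and expels Boc-protected aminoquinoline (standard auxiliary removal, LiOOH cleavage), sulfite reduces the percarboxylate, and the cold non-enolising conditions leave the ring configuration unchanged.

**Step 4**
Reactants: 9 (1α,2α,3β,4β)-2,4-bis[4-(methoxymethoxy)phenyl]cyclobutane-1,3-dicarboxylic acid; 10 2,2,6-trimethyl-4H-1,3-dioxin-4-one (4.6 equiv)
Product: 13 6,6'-{[(1α,2α,3β,4β)-2,4-bis[4-(methoxymethoxy)phenyl]cyclobutane-1,3-diyl]bis(2-oxoethane-2,1-diyl)}bis(2,2-dimethyl-4H-1,3-dioxin-4-one), via bis-acid chloride 11 (not isolated), via lithium dienolate 12 (not isolated)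
Conditions: 9, 1-chloro-N,N,2-trimethylprop-1-en-1-amine (2.4 equiv), CH2Cl2, 0 °C to rt, evaporate; separately 10, LiN(SiMe3)2 (4.4 equiv), THF, −78 °C; add 11 in THF, −78 °C, 1 h; AcOH quench
Reagents that add atoms: 1-chloro-N,N,2-trimethylprop-1-en-1-amine, CC(C)=C(Cl)N(C)C (chlorine, held only in 11); lithium bis(trimethylsilyl)amide, [Li+].C[Si](C)(C)[N-][Si](C)(C)C (lithium, held only in 12)
Why: Neutral acid-chloride formation (no HCl, so the MOM ethers survive) followed by Claisen-type γ-C-acylation of the vinylogous lithium enolate of 10; the second equivalent of dienolate deprotonates the new 1,3-dicarbonyl unit, which protects it from further attack and from enolisation toward the ring, and inverse addition at −78 °C keeps the ring α-carbons from epimerising.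

**Step 5**
Reactants: 13 the bis(6-acylmethyl-dioxinone) from step 4
Product: 15 6,6'-[(1α,2α,3β,4β)-2,4-bis[4-(methoxymethoxy)phenyl]cyclobutane-1,3-diyl]bis(4-hydroxy-2H-pyran-2-one), via bis-acylketene 14 (not isolated)
Conditions: toluene (0.01 M), 110 °C, 1 h
Reagents that add atoms: none
Why: Thermal retro-[4+2] of each dioxinone expels acetone and gives an acylketene that is trapped by the enol of the neighbouring ketone (oxa-6π ring closure/lactonisation) to form the 4-hydroxy-2-pyranone under neutral conditions that touch no stereocentre.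

**Step 6**
Reactants: 15 6,6'-[(1α,2α,3β,4β)-2,4-bis[4-(methoxymethoxy)phenyl]cyclobutane-1,3-diyl]bis(4-hydroxy-2H-pyran-2-one)
Product: 16 6,6'-[(1α,2α,3β,4β)-2,4-bis[4-(methoxymethoxy)phenyl]cyclobutane-1,3-diyl]bis(4-methoxy-2H-pyran-2-one)
Conditions: Me2SO4 (2.6 equiv), K2CO3 (3 equiv), acetone, 50 °C
Reagents that add atoms: dimethyl sulfate, COS(=O)(=O)OC
Why: Williamson-type O-alkylation of the acidic vinylogous-acid hydroxyl (pKa about 5), which under carbonate/dimethyl sulfate conditions favours the 4-methoxy-2-pyranone over the 2-methoxy-4-pyranone isomer; K2CO3 is far too weak to deprotonate the ring methines.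

**Step 7**
Reactants: 16 6,6'-[(1α,2α,3β,4β)-2,4-bis[4-(methoxymethoxy)phenyl]cyclobutane-1,3-diyl]bis(4-methoxy-2H-pyran-2-one)
Product: 17 6,6'-[(1α,2α,3β,4β)-2,4-bis(4-hydroxyphenyl)cyclobutane-1,3-diyl]bis(4-methoxy-2H-pyran-2-one) (CNP0273697.2)
Conditions: HCl (1.25 M in MeOH), MeOH/THF, 45 °C
Reagents that add atoms: none
Why: Acid-catalysed acetal exchange transfers both MOM groups to methanol; the 4-methoxy-2-pyranone is stable to methanolic HCl (any exchange of its methoxy group with methanol is degenerate) and no stereocentre is involved.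

**Compound list**

1 | trans-cyclobutane-1,3-dicarboxylic acid | O=C(O)[C@H]1C[C@H](C(=O)O)C1 | starting material
2 | quinolin-8-amine (8-aminoquinoline) | Nc1cccc2cccnc12 | starting material
3 | trans-N1,N3-di(quinolin-8-yl)cyclobutane-1,3-dicarboxamide | O=C(Nc1cccc2cccnc12)[C@H]1C[C@H](C(=O)Nc2cccc3cccnc23)C1 | intermediate
4 | 1-iodo-4-(methoxymethoxy)benzene | COCOc1ccc(I)cc1 | starting material
5 | (1α,2α,3β)-2-[4-(methoxymethoxy)phenyl]-N1,N3-di(quinolin-8-yl)cyclobutane-1,3-dicarboxamide (racemic; aryl cis to one amide, trans to the other; one enantiomer drawn) | O=C(Nc1cccc2cccnc12)[C@H]1[C@H](c2ccc(OCOC)cc2)[C@H](C(=O)Nc2cccc3cccnc23)C1 | intermediate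
6 | (1α,2α,3β,4β)-2,4-bis[4-(methoxymethoxy)phenyl]-N1,N3-di(quinolin-8-yl)cyclobutane-1,3-dicarboxamide (meso) | O=C(Nc1cccc2cccnc12)[C@H]1[C@H](c2ccc(OCOC)cc2)[C@H](C(=O)Nc2cccc3cccnc23)[C@H]1c1ccc(OCOC)cc1 | intermediate
7 | bis(N-Boc) derivative of 6: di-tert-butyl N,N'-{[(1α,2α,3β,4β)-2,4-bis[4-(methoxymethoxy)phenyl]cyclobutane-1,3-diyl]dicarbonyl}bis(quinolin-8-ylcarbamate) | O=C(N(C(=O)OC(C)(C)C)c1cccc2cccnc12)[C@H]1[C@H](c2ccc(OCOC)cc2)[C@H](C(=O)N(C(=O)OC(C)(C)C)c2cccc3cccnc23)[C@H]1c1ccc(OCOC)cc1 | intermediate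
8 | (1α,2α,3β,4β)-2,4-bis[4-(methoxymethoxy)phenyl]cyclobutane-1,3-dicarboperoxoic acid (dilithium salt in the flask) | OOC(=O)[C@H]1[C@H](c2ccc(OCOC)cc2)[C@H](C(=O)OO)[C@H]1c1ccc(OCOC)cc1 | intermediate
9 | (1α,2α,3β,4β)-2,4-bis[4-(methoxymethoxy)phenyl]cyclobutane-1,3-dicarboxylic acid | O=C(O)[C@H]1[C@H](c2ccc(OCOC)cc2)[C@H](C(=O)O)[C@H]1c1ccc(OCOC)cc1 | intermediate
10 | 2,2,6-trimethyl-4H-1,3-dioxin-4-one | CC1=CC(=O)OC(C)(C)O1 | starting material
11 | (1α,2α,3β,4β)-2,4-bis[4-(methoxymethoxy)phenyl]cyclobutane-1,3-dicarbonyl dichloride | O=C(Cl)[C@H]1[C@H](c2ccc(OCOC)cc2)[C@H](C(=O)Cl)[C@H]1c1ccc(OCOC)cc1 | intermediate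
12 | lithium 2,2-dimethyl-6-methylidene-6H-1,3-dioxin-4-olate (lithium dienolate of 10) | [Li+].C=C1C=C([O-])OC(C)(C)O1 | intermediate
13 | 6,6'-{[(1α,2α,3β,4β)-2,4-bis[4-(methoxymethoxy)phenyl]cyclobutane-1,3-diyl]bis(2-oxoethane-2,1-diyl)}bis(2,2-dimethyl-4H-1,3-dioxin-4-one) | O=C(CC1=CC(=O)OC(C)(C)O1)[C@H]1[C@H](c2ccc(OCOC)cc2)[C@H](C(=O)CC2=CC(=O)OC(C)(C)O2)[C@H]1c1ccc(OCOC)cc1 | intermediate
14 | 1,1'-[(1α,2α,3β,4β)-2,4-bis[4-(methoxymethoxy)phenyl]cyclobutane-1,3-diyl]bis(pent-4-ene-1,3,5-trione) (bis-acylketene) | O=C=CC(=O)CC(=O)[C@H]1[C@H](c2ccc(OCOC)cc2)[C@H](C(=O)CC(=O)C=C=O)[C@H]1c1ccc(OCOC)cc1 | intermediate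
15 | 6,6'-[(1α,2α,3β,4β)-2,4-bis[4-(methoxymethoxy)phenyl]cyclobutane-1,3-diyl]bis(4-hydroxy-2H-pyran-2-one) | Oc1cc(=O)oc([C@H]2[C@H](c3ccc(OCOC)cc3)[C@H](c3cc(O)cc(=O)o3)[C@H]2c2ccc(OCOC)cc2)c1 | intermediate
16 | 6,6'-[(1α,2α,3β,4β)-2,4-bis[4-(methoxymethoxy)phenyl]cyclobutane-1,3-diyl]bis(4-methoxy-2H-pyran-2-one) | COc1cc(=O)oc([C@H]2[C@H](c3ccc(OCOC)cc3)[C@H](c3cc(OC)cc(=O)o3)[C@H]2c2ccc(OCOC)cc2)c1 | intermediate
17 | 6,6'-[(1α,2α,3β,4β)-2,4-bis(4-hydroxyphenyl)cyclobutane-1,3-diyl]bis(4-methoxy-2H-pyran-2-one) (CNP0273697.2) | COc1cc(=O)oc([C@H]2[C@H](c3ccc(O)cc3)[C@H](c3cc(OC)cc(=O)o3)[C@H]2c2ccc(O)cc2)c1 | target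

**Totals**

Total step count: 7. Longest linear sequence: 7 steps (1 to 17); the route is fully linear, with 2, 4 and 10 entering as bought reagents.

**Three steps most likely to fail, each with one fallback**

Step 2 (highest risk). The first-acting amide may arylate a second time on its own face and give the 2,4-cis-diaryl isomer, or the reaction may stall at 5. The wrong isomer is easy to recognise: it shows two different amide environments in the NMR spectrum, whereas centrosymmetric 6 shows one. The fallback sets out from 2 and 4 and comes back to the route at 9; it gives up the one-pot double direction and installs the aryl groups one at a time with a single auxiliary. Bought cis-3-(methoxycarbonyl)cyclobutane-1-carboxylic acid F1 is coupled with 2 (EDC·HCl, DMAP) to give methyl cis-3-(quinolin-8-ylcarbamoyl)cyclobutane-1-carboxylate F2. Arylation with 4 (Pd(OAc)2, AgOAc, PivOH, 90 °C) gives the all-cis methyl 2-[4-(methoxymethoxy)phenyl]-3-(quinolin-8-ylcarbamoyl)cyclobutane-1-carboxylate F3; it stops there because a second arylation would need an all-cis tetrasubstituted ring. Base-mediated epimerisation of the amide-bearing carbon (LiOC(CH3)3, toluene, 50 °C) relieves the all-cis strain and gives the (1α,2α,3β) amide ester F4, in which the amide is trans to aryl and ester. A second arylation with 4, cis to the inverted amide, gives the (1α,2α,3β,4β) diaryl amide ester F5. Boc2O/DMAP followed by LiOH/H2O2 cleaves the auxiliary and the methyl ester to give 9.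

Step 4. The twofold C-acylation at two hindered carbonyls may be incomplete, or ketene formation/enolisation at the acid chloride may epimerise a ring carbon to the 1,3-cis isomer. The fallback sets out from 9 and comes back at 15; it replaces acid chloride, dioxinone and acylketene by a chelation-controlled acylation of an open-chain dianion and a base-induced lactonisation. Compound 9 is converted (MeNHOMe·HCl, EDC·HCl, DMAP, CH2Cl2) into (1α,2α,3β,4β)-N1,N3-dimethoxy-N1,N3-dimethyl-2,4-bis[4-(methoxymethoxy)phenyl]cyclobutane-1,3-dicarboxamide F7. Its stable tetrahedral chelate cannot form a ketene, and it is attacked by the dianion of methyl acetoacetate (NaH, then n-BuLi, THF, 0 °C) to give dimethyl 5,5'-[(1α,2α,3β,4β)-2,4-bis[4-(methoxymethoxy)phenyl]cyclobutane-1,3-diyl]bis(3,5-dioxopentanoate) F8. DBU in toluene at 80 °C closes both lactones with loss of methanol and gives 15.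

Step 3. Boc activation of the two hindered amides may be incomplete, or hydroperoxide may attack the Boc carbonyl and return 6. The fallback sets out from 6 and comes back at 9; it avoids N-activation and uses chelation-assisted catalytic alcoholysis. Heating 6 with nickel bis(2,2,6,6-tetramethylheptane-3,5-dionate) (10 mol %, divalent nickel) in MeOH at 100 °C in a sealed tube gives dimethyl (1α,2α,3β,4β)-2,4-bis[4-(methoxymethoxy)phenyl]cyclobutane-1,3-dicarboxylate F6 and returns 2. Mild saponification (LiOH, THF/H2O, rt) then gives 9.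

**Further compounds**

F1 | step 2 | cis-3-(methoxycarbonyl)cyclobutane-1-carboxylic acid (bought) | COC(=O)[C@H]1C[C@@H](C(=O)O)C1
F2 | step 2 | methyl cis-3-(quinolin-8-ylcarbamoyl)cyclobutane-1-carboxylate | COC(=O)[C@H]1C[C@@H](C(=O)Nc2cccc3cccnc23)C1
F3 | step 2 | methyl (1α,2α,3α)-2-[4-(methoxymethoxy)phenyl]-3-(quinolin-8-ylcarbamoyl)cyclobutane-1-carboxylate (all-cis, racemic) | O=C(Nc1cccc2cccnc12)[C@@H]1[C@H](c2ccc(OCOC)cc2)[C@H](C(=O)OC)C1
F4 | step 2 | methyl (1α,2α,3β)-2-[4-(methoxymethoxy)phenyl]-3-(quinolin-8-ylcarbamoyl)cyclobutane-1-carboxylate (racemic) | O=C(Nc1cccc2cccnc12)[C@H]1[C@H](c2ccc(OCOC)cc2)[C@H](C(=O)OC)C1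
F5 | step 2 | methyl (1α,2α,3β,4β)-2,4-bis[4-(methoxymethoxy)phenyl]-3-(quinolin-8-ylcarbamoyl)cyclobutane-1-carboxylate (racemic) | O=C(Nc1cccc2cccnc12)[C@H]1[C@H](c2ccc(OCOC)cc2)[C@H](C(=O)OC)[C@H]1c1ccc(OCOC)cc1
F6 | step 3 | dimethyl (1α,2α,3β,4β)-2,4-bis[4-(methoxymethoxy)phenyl]cyclobutane-1,3-dicarboxylate | COC(=O)[C@H]1[C@H](c2ccc(OCOC)cc2)[C@H](C(=O)OC)[C@H]1c1ccc(OCOC)cc1
F7 | step 4 | (1α,2α,3β,4β)-N1,N3-dimethoxy-N1,N3-dimethyl-2,4-bis[4-(methoxymethoxy)phenyl]cyclobutane-1,3-dicarboxamide | CON(C)C(=O)[C@H]1[C@H](c2ccc(OCOC)cc2)[C@H](C(=O)N(C)OC)[C@H]1c1ccc(OCOC)cc1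
F8 | step 4 | dimethyl 5,5'-[(1α,2α,3β,4β)-2,4-bis[4-(methoxymethoxy)phenyl]cyclobutane-1,3-diyl]bis(3,5-dioxopentanoate) | COC(=O)CC(=O)CC(=O)[C@H]1[C@H](c2ccc(OCOC)cc2)[C@H](C(=O)CC(=O)CC(=O)OC)[C@H]1c1ccc(OCOC)cc1
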